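**Plan**
L is the flavan unit whose ring B carries C4 of the other unit, U; locants carry L or U. Retrosynthesis removes seven benzyl ethers, then cuts O1L–C8aL (ring C of L), then the C2L–ring B(L) bond (aryllithium plus a tyrosine-derived amide), then in U the C4U–aryl bond (aryl Grignard plus flavanone) and the C2U–aryl bond (conjugate addition to a chromone).
Enabling feature: ring A of L has no 5-oxygen. Its only phenol, C7L–OH, is para to C4aL and meta to C8aL–O1L, so ring A, C4L and C3L are the 4-hydroxyphenyl ring, CH2 and α-carbon of L-tyrosine. The one missing bond, O1L–C8aL, lies ortho to the chain of a para-alkylphenol, which is the carbon a dienone made by dearomatisation at C4aL offers to the C2L hydroxyl.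
Forward order: ring C of U first (chromone → flavanone → 4-arylflav-3-ene → flavan-3-ol); the bromoaryl group on C4U is lithiated and acylated by the tyrosine amide; the ketone is reduced; ring C of L closes last by phenol oxidation, oxa-Michael addition and rearomatisation; one hydrogenolysis ends the route.
Stereochemistry: C3L from L-tyrosine (diazotisation with retention); C2L from chelation-controlled reduction of the α-benzyloxy ketone (anti); C2U from ligand-controlled conjugate addition; C3U and C4U from syn hydroboration anti to the C2U aryl group.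

Key step: step 16

**Remarks**
- Bn = benzyl. "Fl" = the (2R,3S,4R)-3,7-bis(benzyloxy)-2-[3,4-bis(benzyloxy)phenyl]chroman-4-yl group (2,3-trans-3,4-trans).
- L-Tyrosine, 4-bromocatechol, 7-hydroxychromone and 4,5-dibromocatechol are taken as purchased.
- Assumption: in step 8 (R)-t-BuPyOx is taken to deliver the aryl group to the chromone face that gives the (2S)-flavanone, by analogy with its sense on cyclic enones; if the sense is opposite, the (S)-ligand is used.
- Descriptor note: the 2S flavanone and flav-3-ene have the spatial arrangement that is named 2R in the flavan-3-ols. C4U reads S while bromine sits ortho on the attached ring (21, 22) and R once carbon replaces it; the arrangement is the same.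
- A benzyl ether is placed on O3L because it chelates zinc in step 14, cannot migrate to the C2L oxygen, survives the acid of step 16 and blocks five-membered closure there.

**Route**

Step 1
Reactants: 1 L-tyrosine
Product: 4 (S)-2-hydroxy-3-(4-hydroxyphenyl)propanoic acid, via diazonium carboxylate 2 (not isolated), via α-lactone 3 (not isolated)
Conditions: NaNO2, 1 M H2SO4, H2O, 0 °C → rt
Reagents that add atoms: water, O
Why: Diazotisation of an α-amino acid: the carboxylate displaces N2 to give the α-lactone and water opens it, two inversions that leave C3L with the S configuration of L-tyrosine (net retention).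

Step 2
Reactants: 4 (S)-2-hydroxy-3-(4-hydroxyphenyl)propanoic acid
Product: 5 prop-2-en-1-yl (S)-2-hydroxy-3-[4-(prop-2-en-1-yloxy)phenyl]propanoate
Conditions: allyl bromide, K2CO3, DMF, rt
Reagents that add atoms: allyl bromide, C=CCBr
Why: Carbonate deprotonates only the carboxylic acid and the phenol, so O-alkylation (Williamson etherification and carboxylate alkylation) masks both and leaves the secondary alcohol free.

Step 3
Reactants: 5 prop-2-en-1-yl (S)-2-hydroxy-3-[4-(prop-2-en-1-yloxy)phenyl]propanoate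
Product: 6 prop-2-en-1-yl (S)-2-(benzyloxy)-3-[4-(prop-2-en-1-yloxy)phenyl]propanoate
Conditions: BnBr, Ag2O, CH2Cl2, rt, dark
Reagents that add atoms: benzyl bromide, BrCc1ccccc1
Why: Ag2O-mediated O-benzylation of an α-hydroxy ester runs without a strong base, so the α-stereocentre is not enolised.

Step 4
Reactants: 6 prop-2-en-1-yl (S)-2-(benzyloxy)-3-[4-(prop-2-en-1-yloxy)phenyl]propanoate
Product: 7 (S)-2-(benzyloxy)-N-methoxy-N-methyl-3-[4-(prop-2-en-1-yloxy)phenyl]propanamide
Conditions: MeNH(OMe)·HCl, iPrMgCl, THF, −20 → 0 °C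
Reagents that add atoms: N,O-dimethylhydroxylamine hydrochloride, CNOC.Cl
Why: Aminolysis of the ester by the chloromagnesium amide gives the N-methoxy-N-methylamide (Weinreb amide formation) without touching the α-centre.

Step 5
Reactants: 8 4-bromocatechol
Product: 9 1,2-bis(benzyloxy)-4-bromobenzene
Conditions: BnBr, K2CO3, DMF, 60 °C
Reagents that add atoms: benzyl bromide, BrCc1ccccc1
Why: Williamson etherification of both phenols.

Step 6
Reactants: 9 1,2-bis(benzyloxy)-4-bromobenzene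
Product: 11 [3,4-bis(benzyloxy)phenyl]boronic acid, via aryllithium 10 (not isolated)
Conditions: n-BuLi, THF, −78 °C; B(OiPr)3, −78 °C → rt; 1 M HCl
Reagents that add atoms: triisopropyl borate, CC(C)OB(OC(C)C)OC(C)C; water, O
Why: Bromine–lithium exchange, borylation with a trialkyl borate and acid hydrolysis is the standard route to an arylboronic acid.

Step 7
Reactants: 12 7-hydroxychromone
Product: 13 7-(benzyloxy)-4H-chromen-4-one
Conditions: BnBr, K2CO3, acetone, reflux
Reagents that add atoms: benzyl bromide, BrCc1ccccc1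
Why: Williamson etherification of the phenol under conditions too mild to open the pyranone.

Step 8
Reactants: 13 7-(benzyloxy)-4H-chromen-4-one; 11 [3,4-bis(benzyloxy)phenyl]boronic acid
Product: 14 (S)-7-(benzyloxy)-2-[3,4-bis(benzyloxy)phenyl]chroman-4-one
Conditions: Pd(OCOCF3)2 (5 mol%), (R)-t-BuPyOx (6 mol%), NH4PF6 (30 mol%), H2O (5 equiv), ClCH2CH2Cl, 60 °C
Reagents that add atoms: none
Why: Asymmetric conjugate addition of an arylboronic acid to a chromone, catalysed by divalent palladium with a pyridine–oxazoline ligand; the ligand antipode sets C2U.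

Step 9
Reactants: 15 4,5-dibromocatechol
Product: 16 1,2-bis(benzyloxy)-4,5-dibromobenzene
Conditions: BnBr, K2CO3, DMF, 60 °C
Reagents that add atoms: benzyl bromide, BrCc1ccccc1
Why: Williamson etherification of both phenols.

Step 10
Reactants: 16 1,2-bis(benzyloxy)-4,5-dibromobenzene; 14 (S)-7-(benzyloxy)-2-[3,4-bis(benzyloxy)phenyl]chroman-4-one
Product: 19 (S)-7-(benzyloxy)-2-[3,4-bis(benzyloxy)phenyl]-4-[4,5-bis(benzyloxy)-2-bromophenyl]-2H-chromene, via arylmagnesium chloride 17 (not isolated), via tertiary carbinol 18 (not isolated)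
Conditions: 16, iPrMgCl·LiCl, THF, −15 °C; then 14, LaCl3·2LiCl, THF, 0 °C; H2O; then PPTS (cat.), CH2Cl2, rt
Reagents that add atoms: none
Why: Bromine–magnesium exchange on one of two equivalent bromines gives an ortho-bromoaryl Grignard reagent that is stable at this temperature, LaCl3·2LiCl favours 1,2-addition to the enolisable flavanone over deprotonation, and the doubly benzylic carbinol loses water under mild acid to the 4-arylflav-3-ene with C2U untouched.

Step 11
Reactants: 19 (S)-7-(benzyloxy)-2-[3,4-bis(benzyloxy)phenyl]-4-[4,5-bis(benzyloxy)-2-bromophenyl]-2H-chromene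
Product: 21 (2R,3S,4S)-7-(benzyloxy)-2-[3,4-bis(benzyloxy)phenyl]-4-[4,5-bis(benzyloxy)-2-bromophenyl]chroman-3-ol, via C3 alkylborane 20 (not isolated)
Conditions: BH3·THF, THF, 0 °C → rt; then NaOH aq, H2O2, 0 °C → rt
Reagents that add atoms: hydrogen peroxide, OO
Why: Hydroboration–oxidation: borane adds syn across C3=C4 with boron on C3 (remote from the two aryl groups) from the face opposite the C2U aryl, and oxidation with retention gives the 2,3-trans-3,4-trans flavan-3-ol, which sets C3U and C4U.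

Step 12
Reactants: 21 (2R,3S,4S)-7-(benzyloxy)-2-[3,4-bis(benzyloxy)phenyl]-4-[4,5-bis(benzyloxy)-2-bromophenyl]chroman-3-ol
Product: 22 (2R,3S,4S)-3,7-bis(benzyloxy)-2-[3,4-bis(benzyloxy)phenyl]-4-[4,5-bis(benzyloxy)-2-bromophenyl]chroman
Conditions: NaH, BnBr, Bu4NI (cat.), DMF, 0 °C → rt
Reagents that add atoms: benzyl bromide, BrCc1ccccc1
Why: Williamson etherification of the secondary alkoxide, which removes the acidic proton before lithiation.

Step 13
Reactants: 22 (2R,3S,4S)-3,7-bis(benzyloxy)-2-[3,4-bis(benzyloxy)phenyl]-4-[4,5-bis(benzyloxy)-2-bromophenyl]chroman; 7 (S)-2-(benzyloxy)-N-methoxy-N-methyl-3-[4-(prop-2-en-1-yloxy)phenyl]propanamide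
Product: 24 (S)-2-(benzyloxy)-1-[4,5-bis(benzyloxy)-2-Fl-phenyl]-3-[4-(prop-2-en-1-yloxy)phenyl]propan-1-one, via aryllithium 23 (not isolated)
Conditions: 22, n-BuLi, THF, −78 °C; then 7, −78 → −40 °C; H2O
Reagents that add atoms: none
Why: Bromine–lithium exchange and acylation of the aryllithium by the N-methoxy-N-methylamide (Weinreb ketone synthesis); the chelated tetrahedral adduct prevents a second addition and shields the α-centre until the quench.

Step 14
Reactants: 24 (S)-2-(benzyloxy)-1-[4,5-bis(benzyloxy)-2-Fl-phenyl]-3-[4-(prop-2-en-1-yloxy)phenyl]propan-1-one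
Product: 25 (1R,2S)-2-(benzyloxy)-1-[4,5-bis(benzyloxy)-2-Fl-phenyl]-3-[4-(prop-2-en-1-yloxy)phenyl]propan-1-ol
Conditions: Zn(BH4)2, Et2O, −20 → 0 °C
Reagents that add atoms: none
Why: Chelation-controlled reduction: zinc bridges the carbonyl and the α-benzyloxy oxygen and hydride attacks from the side of the α-hydrogen, which gives the anti (1R,2S) alcohol and so sets C2L.

Step 15
Reactants: 25 (1R,2S)-2-(benzyloxy)-1-[4,5-bis(benzyloxy)-2-Fl-phenyl]-3-[4-(prop-2-en-1-yloxy)phenyl]propan-1-ol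
Product: 26 4-{(2S,3R)-2-(benzyloxy)-3-[4,5-bis(benzyloxy)-2-Fl-phenyl]-3-hydroxypropyl}phenol
Conditions: Pd(PPh3)4 (5 mol%), morpholine, THF, rt
Reagents that add atoms: none
Why: Zerovalent palladium ionises the allyl aryl ether to a π-allyl complex that morpholine captures (Tsuji–Trost deallylation), which frees the single phenol and leaves the benzyl ethers.

Step 16
Reactants: 26 4-{(2S,3R)-2-(benzyloxy)-3-[4,5-bis(benzyloxy)-2-Fl-phenyl]-3-hydroxypropyl}phenol
Product: 29 (2R,3S)-3-(benzyloxy)-2-[4,5-bis(benzyloxy)-2-Fl-phenyl]chroman-7-ol, via methoxydienone 27 (not isolated), via oxa-Michael adduct 28 (not isolated)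
Conditions: PhI(OAc)2 (1.1 equiv), MeOH/CH2Cl2 3:1, 0 °C; concentrate; then camphorsulfonic acid (0.2 equiv), 4 Å molecular sieves, CH2Cl2, 0 °C → rt
Reagents that add atoms: none
Why: Proposed new method: PhI(OAc)2 binds the only free phenol by ligand exchange at trivalent iodine and, in a two-electron step with methanol capture at C4aL, gives the 4-methoxycyclohexa-2,5-dienone 27; camphorsulfonic acid then lets the C2L hydroxyl add to a dienone β-carbon (the future C8aL) to give 28, whose enol is a cyclohexa-1,3-diene with a doubly allylic methoxy group, so that ionisation to an arenium ion and loss of the C8aL proton restore the arene with O1L on C8aL and the phenol on C7L. The closest known reaction types are the oxidation of 4-alkylphenols to quinol ethers by trivalent iodine or at an anode, the oxa-Michael closure of tethered alcohols onto cyclohexadienones and the acid aromatisation of nucleophile adducts of quinol ethers and quinone monoketals to meta-substituted phenols; they have not been run as one sequence to make a chroman. Ring C of L is the only ring closed, in the 6-exo-trig mode. No lasting stereocentre is made: C4aL and C8aL become aromatic, the two β-carbons are constitutionally equivalent so both adducts give the same chroman, and C2L keeps its own C–O bond, which carries the anti relation of step 14 into the 2,3-trans ring. The step needs oxidation of one ring among four oxygenated arenes, six- rather than five-membered closure, and Michael addition rather than ipso capture by the side chain: the single O–H that can bind iodine secures the first (benzyloxyarenes, whose anodic potentials overlap with that of a neutral phenol, are not touched), the benzyl ether on O3L the second, and methanol as solvent together with the hindered C2L hydroxyl the third. Methanol is removed before the acid is added so that it cannot compete as the Michael donor.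

Step 17
Reactants: 29 (2R,3S)-3-(benzyloxy)-2-[4,5-bis(benzyloxy)-2-Fl-phenyl]chroman-7-ol
Product: 30 (2R,3S)-2-{2-[(2R,3S,4R)-2-(3,4-dihydroxyphenyl)-3,7-dihydroxychroman-4-yl]-4,5-dihydroxyphenyl}chroman-3,7-diol
Conditions: H2 (1 atm), Pd(OH)2 on carbon, THF/MeOH, rt
Reagents that add atoms: none
Why: Hydrogenolysis of all seven benzyl ethers; the benzylic C–O bonds of the two pyran rings are aryl alkyl ethers and should survive these mild conditions.

**Compound list**
1 | L-tyrosine | N[C@@H](Cc1ccc(O)cc1)C(=O)O | starting material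
2 | (S)-1-carboxylato-2-(4-hydroxyphenyl)ethane-1-diazonium | N#[N+][C@@H](Cc1ccc(O)cc1)C(=O)[O-] | intermediate
3 | (R)-3-(4-hydroxybenzyl)oxiran-2-one | O=C1O[C@@H]1Cc1ccc(O)cc1 | intermediate
4 | (S)-2-hydroxy-3-(4-hydroxyphenyl)propanoic acid | O[C@@H](Cc1ccc(O)cc1)C(=O)O | intermediate
5 | prop-2-en-1-yl (S)-2-hydroxy-3-[4-(prop-2-en-1-yloxy)phenyl]propanoate | O[C@@H](Cc1ccc(OCC=C)cc1)C(=O)OCC=C | intermediate
6 | prop-2-en-1-yl (S)-2-(benzyloxy)-3-[4-(prop-2-en-1-yloxy)phenyl]propanoate | C=CCOC(=O)[C@H](Cc1ccc(OCC=C)cc1)OCc1ccccc1 | intermediate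
7 | (S)-2-(benzyloxy)-N-methoxy-N-methyl-3-[4-(prop-2-en-1-yloxy)phenyl]propanamide | CON(C)C(=O)[C@H](Cc1ccc(OCC=C)cc1)OCc1ccccc1 | intermediate
8 | 4-bromocatechol | Oc1ccc(Br)cc1O | starting material
9 | 1,2-bis(benzyloxy)-4-bromobenzene | Brc1ccc(OCc2ccccc2)c(OCc2ccccc2)c1 | intermediate
10 | [3,4-bis(benzyloxy)phenyl]lithium | [Li]c1ccc(OCc2ccccc2)c(OCc2ccccc2)c1 | intermediate
11 | [3,4-bis(benzyloxy)phenyl]boronic acid | OB(O)c1ccc(OCc2ccccc2)c(OCc2ccccc2)c1 | intermediate
12 | 7-hydroxychromone | O=c1ccoc2cc(O)ccc12 | starting material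
13 | 7-(benzyloxy)-4H-chromen-4-one | O=c1ccoc2cc(OCc3ccccc3)ccc12 | intermediate
14 | (S)-7-(benzyloxy)-2-[3,4-bis(benzyloxy)phenyl]chroman-4-one | O=C1C[C@@H](c2ccc(OCc3ccccc3)c(OCc3ccccc3)c2)Oc2cc(OCc3ccccc3)ccc12 | intermediate
15 | 4,5-dibromocatechol | Oc1cc(Br)c(Br)cc1O | starting material
16 | 1,2-bis(benzyloxy)-4,5-dibromobenzene | Brc1cc(OCc2ccccc2)c(OCc2ccccc2)cc1Br | intermediate
17 | [4,5-bis(benzyloxy)-2-bromophenyl]magnesium chloride (LiCl complex) | Cl[Mg]c1cc(OCc2ccccc2)c(OCc2ccccc2)cc1Br | intermediate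
18 | (2S)-7-(benzyloxy)-2-[3,4-bis(benzyloxy)phenyl]-4-[4,5-bis(benzyloxy)-2-bromophenyl]chroman-4-ol, both C4 epimers | OC1(c2cc(OCc3ccccc3)c(OCc3ccccc3)cc2Br)C[C@@H](c2ccc(OCc3ccccc3)c(OCc3ccccc3)c2)Oc2cc(OCc3ccccc3)ccc12 | intermediate
19 | (S)-7-(benzyloxy)-2-[3,4-bis(benzyloxy)phenyl]-4-[4,5-bis(benzyloxy)-2-bromophenyl]-2H-chromene | Brc1cc(OCc2ccccc2)c(OCc2ccccc2)cc1C1=C[C@@H](c2ccc(OCc3ccccc3)c(OCc3ccccc3)c2)Oc2cc(OCc3ccccc3)ccc12 | intermediate
20 | C3 borane of 21 (BH2 in place of the C3 hydroxyl, same 2,3-trans-3,4-trans arrangement) | Brc1cc(OCc2ccccc2)c(OCc2ccccc2)cc1[C@@H]1c2ccc(OCc3ccccc3)cc2O[C@H](c2ccc(OCc3ccccc3)c(OCc3ccccc3)c2)[C@H]1B | intermediate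
21 | (2R,3S,4S)-7-(benzyloxy)-2-[3,4-bis(benzyloxy)phenyl]-4-[4,5-bis(benzyloxy)-2-bromophenyl]chroman-3-ol | Brc1cc(OCc2ccccc2)c(OCc2ccccc2)cc1[C@@H]1c2ccc(OCc3ccccc3)cc2O[C@H](c2ccc(OCc3ccccc3)c(OCc3ccccc3)c2)[C@H]1O | intermediate
22 | (2R,3S,4S)-3,7-bis(benzyloxy)-2-[3,4-bis(benzyloxy)phenyl]-4-[4,5-bis(benzyloxy)-2-bromophenyl]chroman | Brc1cc(OCc2ccccc2)c(OCc2ccccc2)cc1[C@@H]1c2ccc(OCc3ccccc3)cc2O[C@H](c2ccc(OCc3ccccc3)c(OCc3ccccc3)c2)[C@H]1OCc1ccccc1 | intermediate
23 | [4,5-bis(benzyloxy)-2-Fl-phenyl]lithium (lithium in place of the bromine of 22) | [Li]c1cc(OCc2ccccc2)c(OCc2ccccc2)cc1[C@@H]1c2ccc(OCc3ccccc3)cc2O[C@H](c2ccc(OCc3ccccc3)c(OCc3ccccc3)c2)[C@H]1OCc1ccccc1 | intermediate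
24 | (S)-2-(benzyloxy)-1-[4,5-bis(benzyloxy)-2-Fl-phenyl]-3-[4-(prop-2-en-1-yloxy)phenyl]propan-1-one | C=CCOc1ccc(cc1)C[C@H](OCc1ccccc1)C(=O)c1cc(OCc2ccccc2)c(OCc2ccccc2)cc1[C@@H]1c2ccc(OCc3ccccc3)cc2O[C@H](c2ccc(OCc3ccccc3)c(OCc3ccccc3)c2)[C@H]1OCc1ccccc1 | intermediate
25 | (1R,2S)-2-(benzyloxy)-1-[4,5-bis(benzyloxy)-2-Fl-phenyl]-3-[4-(prop-2-en-1-yloxy)phenyl]propan-1-ol | C=CCOc1ccc(cc1)C[C@H](OCc1ccccc1)[C@H](O)c1cc(OCc2ccccc2)c(OCc2ccccc2)cc1[C@@H]1c2ccc(OCc3ccccc3)cc2O[C@H](c2ccc(OCc3ccccc3)c(OCc3ccccc3)c2)[C@H]1OCc1ccccc1 | intermediate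
26 | 4-{(2S,3R)-2-(benzyloxy)-3-[4,5-bis(benzyloxy)-2-Fl-phenyl]-3-hydroxypropyl}phenol | Oc1ccc(cc1)C[C@H](OCc1ccccc1)[C@H](O)c1cc(OCc2ccccc2)c(OCc2ccccc2)cc1[C@@H]1c2ccc(OCc3ccccc3)cc2O[C@H](c2ccc(OCc3ccccc3)c(OCc3ccccc3)c2)[C@H]1OCc1ccccc1 | intermediate
27 | 4-{(2S,3R)-2-(benzyloxy)-3-[4,5-bis(benzyloxy)-2-Fl-phenyl]-3-hydroxypropyl}-4-methoxycyclohexa-2,5-dien-1-one | COC1(C=CC(=O)C=C1)C[C@H](OCc1ccccc1)[C@H](O)c1cc(OCc2ccccc2)c(OCc2ccccc2)cc1[C@@H]1c2ccc(OCc3ccccc3)cc2O[C@H](c2ccc(OCc3ccccc3)c(OCc3ccccc3)c2)[C@H]1OCc1ccccc1 | intermediate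
28 | cis-fused (2R,3S)-3-(benzyloxy)-2-[4,5-bis(benzyloxy)-2-Fl-phenyl]-4a-methoxy-2,3,4,4a,8,8a-hexahydro-7H-chromen-7-one, both ring-fusion diastereomers | COC12C=CC(=O)CC1O[C@H](c1cc(OCc3ccccc3)c(OCc3ccccc3)cc1[C@@H]1c3ccc(OCc4ccccc4)cc3O[C@H](c3ccc(OCc4ccccc4)c(OCc4ccccc4)c3)[C@H]1OCc1ccccc1)[C@@H](OCc1ccccc1)C2 | intermediate
29 | (2R,3S)-3-(benzyloxy)-2-[4,5-bis(benzyloxy)-2-Fl-phenyl]chroman-7-ol | Oc1ccc2c(c1)O[C@H](c1cc(OCc3ccccc3)c(OCc3ccccc3)cc1[C@@H]1c3ccc(OCc4ccccc4)cc3O[C@H](c3ccc(OCc4ccccc4)c(OCc4ccccc4)c3)[C@H]1OCc1ccccc1)[C@@H](OCc1ccccc1)C2 | intermediate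
30 | (2R,3S)-2-{2-[(2R,3S,4R)-2-(3,4-dihydroxyphenyl)-3,7-dihydroxychroman-4-yl]-4,5-dihydroxyphenyl}chroman-3,7-diol | Oc1ccc2c(c1)O[C@H](c1cc(O)c(O)cc1[C@@H]1c3ccc(O)cc3O[C@H](c3ccc(O)c(O)c3)[C@H]1O)[C@@H](O)C2 | target

**Count**
Total steps: 17. Longest linear sequence: 11 steps (8 → 9 → 11 → 14 → 19 → 21 → 22 → 24 → 25 → 26 → 29 → 30; steps 5, 6, 8, 10, 11, 12, 13, 14, 15, 16, 17).

**Steps most likely to fail**

1. Step 16. The side-chain hydroxyl may capture the ipso carbon during the oxidation (spiro-etherification), or the dienone may lose methanol towards a quinone methide or suffer an alkyl shift before the Michael addition, so that ring C of L does not close. The fallback uses known chemistry, a cine-substitution through an aryne, and sets out from phenol 26. Ortho-bromination of the free phenol, the most reactive ring under amine catalysis (N-bromosuccinimide, catalytic diisopropylamine, CH2Cl2), would give 2-bromo-4-{(2S,3R)-2-(benzyloxy)-3-[4,5-bis(benzyloxy)-2-Fl-phenyl]-3-hydroxypropyl}phenol F1. Benzylation (BnBr, K2CO3, acetone) would give its benzyl ether F2. Excess lithium 2,2,6,6-tetramethylpiperidide in THF (−78 → 0 °C) would remove HBr to give the 3-benzyloxyaryne F3 (as its C2L alkoxide, not isolated). The alkoxide adds to the aryne carbon next to the side chain, the position meta to the benzyloxy group as in cine-substitution of ortho-haloanisoles, and the tether allows no other closure. This gives (2R,3S)-3,7-bis(benzyloxy)-2-[4,5-bis(benzyloxy)-2-Fl-phenyl]chroman F4, and hydrogenolysis as in step 17 comes back to the route at 30.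

2. Step 10. The flavanone may be deprotonated at C3U and open by retro-oxa-Michael reaction, which erodes the C2U configuration, or the ortho-bromoaryl Grignard reagent may lose magnesium halide to a benzyne before it adds. The fallback replaces carbonyl addition by cross-coupling and sets out from flavanone 14 and dibromide 16. Tf2O with 2,6-di-tert-butyl-4-methylpyridine in CH2Cl2 would give (S)-7-(benzyloxy)-2-[3,4-bis(benzyloxy)phenyl]-2H-chromen-4-yl trifluoromethanesulfonate F5 without passing through an enolate. The arylmagnesium 17 made from 16, quenched with B(OiPr)3 and dilute acid, would give [4,5-bis(benzyloxy)-2-bromophenyl]boronic acid F6. Suzuki–Miyaura coupling (Pd(PPh3)4, K3PO4, dioxane/H2O, 60 °C), in which the alkenyl triflate should react ahead of the hindered, electron-rich aryl bromide, comes back to the route at flav-3-ene 19.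

3. Step 11. Hydroboration of the hindered trisubstituted alkene may be slow, or boron may go to the wrong face or to C4U. The fallback arylates a flavan-4-yl cation, replaces steps 10 and 11 together, and sets out from flavanone 14 and bromoarene 9. Hydroxylation of the potassium enolate of 14 (KN(SiMe3)2, THF, −78 °C, then 2-(phenylsulfonyl)-3-phenyloxaziridine) would give (2R,3R)-7-(benzyloxy)-2-[3,4-bis(benzyloxy)phenyl]-3-hydroxychroman-4-one F7. NaBH4 in MeOH/THF would give (2R,3S,4R)-7-(benzyloxy)-2-[3,4-bis(benzyloxy)phenyl]chroman-3,4-diol F8. BF3·OEt2 in CH2Cl2 (−78 → 0 °C) with an excess of 9 would ionise C4U and arylate it (Friedel–Crafts) para to a benzyloxy group and ortho to bromine, trans to the C3U hydroxyl, which comes back to the route at 21.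

**Further compounds**
F1 | step 16 | 2-bromo-4-{(2S,3R)-2-(benzyloxy)-3-[4,5-bis(benzyloxy)-2-Fl-phenyl]-3-hydroxypropyl}phenol | Oc1ccc(cc1Br)C[C@H](OCc1ccccc1)[C@H](O)c1cc(OCc2ccccc2)c(OCc2ccccc2)cc1[C@@H]1c2ccc(OCc3ccccc3)cc2O[C@H](c2ccc(OCc3ccccc3)c(OCc3ccccc3)c2)[C@H]1OCc1ccccc1
F2 | step 16 | (1R,2S)-2-(benzyloxy)-3-[4-(benzyloxy)-3-bromophenyl]-1-[4,5-bis(benzyloxy)-2-Fl-phenyl]propan-1-ol | c1ccccc1COc1ccc(cc1Br)C[C@H](OCc1ccccc1)[C@H](O)c1cc(OCc2ccccc2)c(OCc2ccccc2)cc1[C@@H]1c2ccc(OCc3ccccc3)cc2O[C@H](c2ccc(OCc3ccccc3)c(OCc3ccccc3)c2)[C@H]1OCc1ccccc1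
F3 | step 16 | aryne from F2 (triple bond between the former C–Br carbon and the carbon next to the side chain; not isolated) | c1ccccc1COC1=CC=C(C#C1)C[C@H](OCc1ccccc1)[C@H](O)c1cc(OCc2ccccc2)c(OCc2ccccc2)cc1[C@@H]1c2ccc(OCc3ccccc3)cc2O[C@H](c2ccc(OCc3ccccc3)c(OCc3ccccc3)c2)[C@H]1OCc1ccccc1
F4 | step 16 | (2R,3S)-3,7-bis(benzyloxy)-2-[4,5-bis(benzyloxy)-2-Fl-phenyl]chroman | c1ccccc1COc1ccc2c(c1)O[C@H](c1cc(OCc3ccccc3)c(OCc3ccccc3)cc1[C@@H]1c3ccc(OCc4ccccc4)cc3O[C@H](c3ccc(OCc4ccccc4)c(OCc4ccccc4)c3)[C@H]1OCc1ccccc1)[C@@H](OCc1ccccc1)C2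
F5 | step 10 | (S)-7-(benzyloxy)-2-[3,4-bis(benzyloxy)phenyl]-2H-chromen-4-yl trifluoromethanesulfonate | O=S(=O)(OC1=C[C@@H](c2ccc(OCc3ccccc3)c(OCc3ccccc3)c2)Oc2cc(OCc3ccccc3)ccc12)C(F)(F)F
F6 | step 10 | [4,5-bis(benzyloxy)-2-bromophenyl]boronic acid | OB(O)c1cc(OCc2ccccc2)c(OCc2ccccc2)cc1Br
F7 | step 11 | (2R,3R)-7-(benzyloxy)-2-[3,4-bis(benzyloxy)phenyl]-3-hydroxychroman-4-one | O=C1c2ccc(OCc3ccccc3)cc2O[C@H](c2ccc(OCc3ccccc3)c(OCc3ccccc3)c2)[C@H]1O
F8 | step 11 | (2R,3S,4R)-7-(benzyloxy)-2-[3,4-bis(benzyloxy)phenyl]chroman-3,4-diol | O[C@@H]1c2ccc(OCc3ccccc3)cc2O[C@H](c2ccc(OCc3ccccc3)c(OCc3ccccc3)c2)[C@H]1O
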